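1. You see less target in larch at 20.0 min than in maple at 60.0 min, though both flasks have lost about the same substrate.

| setting | maple | larch | grey | amber | green |
|---|---|---|---|---|---|
| substrate | 0.40 M | 0.40 M | 0.40 M | 0.40 M | 0.40 M |
| partner | 0.60 equiv | 0.60 equiv | 0.600 equiv | 0.600 equiv | 0.600 equiv |
| catalyst | 0.19 mol% | 0.76 mol% | 0.38 mol% | 0.38 mol% | 0.38 mol% |
| temperature | 100 °C | 122 °C | 110 °C | 90 °C | 130 °C |
| remark | run made earlier | run made earlier |  |  |  |
| time |  |  | 30 min | 30 min | 30 min |

- maple (time / min: target / %, substrate / %): 5.00: 14.3, 75.1; 8.00: 17.3, 66.1; 15.0: 21.8, 51.3; 30.0: 22.8, 35.5; 60.0: 19.8, 22.9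
- larch (time / min: target / %, substrate / %): 1.50: 11.0, 71.2; 3.00: 14.5, 55.2; 6.00: 15.7, 39.3; 12.0: 14.8, 26.5; 20.0: 10.7, 21.2

(readings scatter by 0.5 percentage points)

* the flask with the highest amount of target, in percent of the substrate charged ("all alike" if they lie within 1.5 percentage points) (grey / amber / green / all alike)
* final target, as a percentage of the substrate charged, in grey
* final target, as a percentage of the substrate charged, in amber
* final target, as a percentage of the substrate charged, in green

2. Open the ledger at the last maple reading. Substrate still there: 22.9%. Target: 19.8%. Not read: the remaining 57.3%.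

3. Partner is the limiting reagent at 0.60 equiv, yet the substrate gone from maple stands at 77.1%. So the books need a route that spends no partner.

4. Follow one substrate molecule that has left. Its chance of standing as target is the kept share (an integral selectivity): 25.7% in maple, 13.6% in larch.

5. Catalyst and temperature both differ between these runs, so charging the drop to temperature is my guess. On that guess, a rise of 23.9 K halves the kept share at matched conversion: call it the halving span.

6. My reckoning holds the substrate gone at maple's last figure, a crude step, since the three new flasks differ from maple in temperature, loading and time. The span gives amber a kept share of 34.3%, so I reckon near 26.4% of target there. It gives grey 19.2%, so I reckon near 14.8%. It gives green 10.8%, so I reckon near 8.33%.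

7. The forecast names amber, with 24% there, 16.5% in grey and 5% in green, on the ground that “higher temperature favours side reaction and loss”. We share the order, but my figure stands above its own in amber and green and below it in grey.

8. The flasks give 25.0% in amber, 16.6% in grey and 4.28% in green, so amber leads.

    substrate + target → side product (k = 0.194 M⁻¹ min⁻¹, Ea = 98.0 kJ mol⁻¹)
    substrate ⇌ dormant form (K = 0.410, k = 0.0204 min⁻¹, Ea = 128 kJ mol⁻¹, ΔH = −13.0 kJ mol⁻¹)
    substrate + partner ⇌ isomer of the product (K = 920 M⁻¹, k = 0.119 M⁻¹ min⁻¹, Ea = 78.0 kJ mol⁻¹, ΔH = −39.0 kJ mol⁻¹)
    target + catalyst ⇌ isomer of the product + catalyst, rate k4*[catalyst]*[target] forward; the back reaction follows from the equilibrium constant (k = 1.63 M⁻¹ min⁻¹, Ea = 69.0 kJ mol⁻¹)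
    substrate + partner ⇌ target (K = 27.0 M⁻¹, k = 0.296 M⁻¹ min⁻¹, Ea = 60.0 kJ mol⁻¹, ΔH = −13.0 kJ mol⁻¹)
    (constants at 110 °C)

Amber leads green by 21 percentage points. Take away what temperature does to the passing of substrate + target into side product and that gap shrinks to 5.5 points, the largest single effect. Grey keeps 21.6% of its converted substrate, dormant form counted as converted, against the span's 19.2%. In the neighbour, grey run at 125 °C, the span reckons 10.5% target from the substrate gone there, and the flask holds 6.66%.

The data are calculated on assumed constants.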